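Ring atoms are called C1 (quaternary C–OH), C2 (CH–OAc), C3=C4, C5 and C6 (CH–OBz) and C7 (CH2OAc); O1–O7 are the oxygens on them.

- **Cuts:** after removal of the four acyl groups, C2–C3 and C5–C6 are cut, a [3+3] dissection of the cyclohexene into a C6–C1(–C7)–C2 piece with both ends as formyl groups (O1/O7 tied as an acetonide) and a C3–C4–C5 piece.
- **Enabling feature:** C5 carries oxygen next to the ring double bond C3=C4, and C2 and C6 are both carbinol carbons on the quaternary C1. C3–C4–C5 is therefore the retron of a γ-oxygenated allyl unit nucleophilic at both ends (silicon on C3, carbamate oxygen on C5), and C2–C1–C6 of a malondialdehyde that cannot enolise.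
- **Forward order:** the dialdehyde is made in three steps and the allyl carbamate in one. The only carbocycle closes in the key step: the titanated carbamate adds through C3 to one formyl group (C2–C3), and the allylsilane so formed closes through C5 on the other (C5–C6), losing Me3Si.
- **Stereochemistry:** C2 (and the transient C3–Si centre) come from (−)-sparteine by reagent control; C1 from Felkin–Anh selection between the two enantiotopic formyl groups; C5 by anti-SE2′ chirality transfer from C3 through the Z enol carbamate; C6 trans to C5 from the open transition state.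
- **Endgame:** O2 is silylated, the carbamate is reduced off, O5/O6 are benzoylated, acid frees O1, O2 and O7, and the primary and secondary hydroxyls are acetylated while the tertiary one stays free.

Key step: step 5

Remark (assumption): (−)-sparteine is taken to give the (S)-configured α-lithio carbamate, as it does with (E)-but-2-enyl N,N-diisopropylcarbamate, and lithium–titanium exchange to go with inversion; should the opposite sense be found, the (+)-sparteine surrogate would be used instead.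

Step 1
Reactants: 1 2-methylenepropane-1,3-diol
Product: 2 2-(hydroxymethyl)propane-1,2,3-triol
Conditions: OsO4 (cat.), NMO, acetone/H2O, rt
Reagents that add atoms: N-methylmorpholine N-oxide C[N+]1([O-])CCOCC1; water O
Why: Catalytic OsO4 adds across the only C=C bond (syn-dihydroxylation, NMO as reoxidant) to give the achiral tetraol, so no stereocontrol is needed.

Step 2
Reactants: 2 2-(hydroxymethyl)propane-1,2,3-triol
Product: 3 (2,2-dimethyl-1,3-dioxolane-4,4-diyl)dimethanol
Conditions: 2,2-dimethoxypropane, TsOH (cat.), DMF, rt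
Reagents that add atoms: 2,2-dimethoxypropane COC(C)(C)OC
Why: Acid-catalysed acetal exchange under thermodynamic control should tie the tertiary hydroxyl and one CH2OH into the five-membered dioxolane (the six-membered dioxane alternative carries an axial methyl group), leaving two equivalent CH2OH groups.

Step 3
Reactants: 3 (2,2-dimethyl-1,3-dioxolane-4,4-diyl)dimethanol
Product: 4 2,2-dimethyl-1,3-dioxolane-4,4-dicarbaldehyde
Conditions: (COCl)2, DMSO, CH2Cl2, −78 °C; Et3N, −78 → 0 °C; used crude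
Reagents that add atoms: none
Why: Swern oxidation turns both neopentyl primary alcohols into formyl groups; the product is a 2,2-disubstituted malondialdehyde that cannot enolise and is taken on without purification.

Step 4
Reactants: 5 (E)-3-(trimethylsilyl)prop-2-en-1-ol
Product: 6 (E)-3-(trimethylsilyl)prop-2-en-1-yl N,N-diisopropylcarbamate
Conditions: NaH, THF, 0 °C; iPr2NCOCl, reflux
Reagents that add atoms: N,N-diisopropylcarbamoyl chloride CC(C)N(C(C)C)C(Cl)=O
Why: O-Acylation of the sodium alkoxide by the carbamoyl chloride gives the carbamate that will direct α-lithiation; the E vinylsilane is not touched.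

Step 5
Reactants: 6 (E)-3-(trimethylsilyl)prop-2-en-1-yl N,N-diisopropylcarbamate; 4 2,2-dimethyl-1,3-dioxolane-4,4-dicarbaldehyde
Product: 10 (1R,2S,5R,6S)-1-(hydroxymethyl)cyclohex-3-ene-1,2,5,6-tetrol 1,7-O-isopropylidene acetal 5-(N,N-diisopropylcarbamate), via lithiated carbamate 7 (not isolated), via allyltitanium reagent 8 (not isolated), via titanium homoaldolate 9 (not isolated)
Conditions: s-BuLi, (−)-sparteine, toluene, −78 °C; ClTi(OiPr)3, −78 °C; added to 4, toluene, −78 °C; then BF3·OEt2, CH2Cl2, −78 → −40 °C; aq. NaHCO3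
Reagents that add atoms: none
Why: Proposed new method: sparteine-mediated α-lithiation of 6 and Li→Ti exchange give the configurationally defined allyltitanium 8, whose γ-carbon C3 adds to one formyl group of 4 through a chair Zimmerman–Traxler transition state (C2–C3 bond, 2,3-anti, Z enol carbamate), and BF3 then activates the remaining formyl group so that the α-substituted γ-carbamoyloxy allylsilane in 9 attacks it through C5 in an anti-SE2′ process (C5–C6 bond) with loss of Me3Si and shift of the double bond to C3=C4. The closest known reaction types are the homoaldol addition of titanated 2-alkenyl carbamates to aldehydes and the intramolecular Hosomi–Sakurai allylsilane–aldehyde cyclisation; what is new is their union on a 2,2-disubstituted malondialdehyde, so that one three-carbon reagent bridges both formyl groups. The cyclohexene closes in a 6-exo-trig sense at the aldehyde carbon, with the whole allyl unit C3–C4–C5 inside the new ring. C2 and C3 are set by the (R)-titanium centre derived from (−)-sparteine (reagent control); C1 follows from Felkin–Anh discrimination between the two enantiotopic formyl groups (C1–O anti to the incoming carbon, the spectator formyl group as the small substituent, the weakly Lewis acidic titanium reagent reacting without chelation), which places O1 trans to O2; C5 is set by chirality transfer from the C3–Si centre with the Z carbamate oxygen inside (O5 cis to O2), and C6 by the antiperiplanar, dipole-minimised approach that places O6 trans to O5. The step needs mono-addition (one equivalent of 8 added to 4; the second formyl group is neopentyl and flanked by the bulky titanium alkoxide), attack through C5 and not C4 (β-silicon effect, weak donor ability of the carbamate oxygen) and ring closure faster than Peterson elimination of the β-silyl alkoxide (−78 °C; a titanium-bound oxygen is a poor leaving group).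

Step 6
Reactants: 10 (1R,2S,5R,6S)-1-(hydroxymethyl)cyclohex-3-ene-1,2,5,6-tetrol 1,7-O-isopropylidene acetal 5-(N,N-diisopropylcarbamate)
Product: 11 (1S,2S,5R,6S)-2-O-(tert-butyldimethylsilyl)-1,7-O-isopropylidene-1-(hydroxymethyl)cyclohex-3-ene-1,2,5,6-tetrol 5-(N,N-diisopropylcarbamate)
Conditions: TBSOTf (1.05 equiv), 2,6-lutidine, CH2Cl2, −78 °C
Reagents that add atoms: tert-butyldimethylsilyl trifluoromethanesulfonate CC(C)(C)[Si](C)(C)OS(=O)(=O)C(F)(F)F
Why: Silylation with the silyl triflate at −78 °C should take the C2 hydroxyl, whose second neighbour is the sp2 carbon C3, in preference to the C6 hydroxyl, which is wedged between the spiro carbon C1 and the carbamate-bearing C5.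

Step 7
Reactants: 11 (1S,2S,5R,6S)-2-O-(tert-butyldimethylsilyl)-1,7-O-isopropylidene-1-(hydroxymethyl)cyclohex-3-ene-1,2,5,6-tetrol 5-(N,N-diisopropylcarbamate)
Product: 12 (1S,2S,5R,6S)-2-O-(tert-butyldimethylsilyl)-1,7-O-isopropylidene-1-(hydroxymethyl)cyclohex-3-ene-1,2,5,6-tetrol
Conditions: LiAlH4, THF, reflux; Rochelle salt work-up
Reagents that add atoms: none
Why: LiAlH4 reduces the carbamate carbonyl and releases the C5 alkoxide with the C5–O bond intact (configuration retained), while silyl ether, acetal and the isolated double bond are inert to hydride.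

Step 8
Reactants: 12 (1S,2S,5R,6S)-2-O-(tert-butyldimethylsilyl)-1,7-O-isopropylidene-1-(hydroxymethyl)cyclohex-3-ene-1,2,5,6-tetrol
Product: 13 (1S,2S,5R,6S)-5,6-di-O-benzoyl-2-O-(tert-butyldimethylsilyl)-1,7-O-isopropylidene-1-(hydroxymethyl)cyclohex-3-ene-1,2,5,6-tetrol
Conditions: BzCl, pyridine, DMAP (cat.), CH2Cl2, 0 → 40 °C
Reagents that add atoms: benzoyl chloride O=C(Cl)c1ccccc1
Why: DMAP-catalysed acylation esterifies both secondary hydroxyls of the trans-diol without touching any stereocentre.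

Step 9
Reactants: 13 (1S,2S,5R,6S)-5,6-di-O-benzoyl-2-O-(tert-butyldimethylsilyl)-1,7-O-isopropylidene-1-(hydroxymethyl)cyclohex-3-ene-1,2,5,6-tetrol
Product: 14 (1R,2S,5R,6S)-1-(hydroxymethyl)cyclohex-3-ene-1,2,5,6-tetrol 5,6-dibenzoate
Conditions: TFA/H2O, THF, 0 °C → rt
Reagents that add atoms: none
Why: Aqueous trifluoroacetic acid hydrolyses the isopropylidene acetal and the secondary silyl ether in one pot, conditions under which benzoates neither cleave nor readily migrate.

Step 10
Reactants: 14 (1R,2S,5R,6S)-1-(hydroxymethyl)cyclohex-3-ene-1,2,5,6-tetrol 5,6-dibenzoate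
Product: 15 [(1R,2S,5R,6S)-2-acetoxy-5,6-bis(benzoyloxy)-1-hydroxycyclohex-3-en-1-yl]methyl acetate
Conditions: Ac2O, pyridine, CH2Cl2, 0 °C → rt
Reagents that add atoms: acetic anhydride CC(=O)OC(C)=O
Why: Acetic anhydride in pyridine without an acyl-transfer catalyst acetylates the primary C7 and the secondary allylic C2 hydroxyl and leaves the tertiary C1 hydroxyl free, which completes the target with all four stereocentres as set in step 5.

Compound list
1 | 2-methylenepropane-1,3-diol | C=C(CO)CO | starting material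
2 | 2-(hydroxymethyl)propane-1,2,3-triol | OCC(O)(CO)CO | intermediate
3 | (2,2-dimethyl-1,3-dioxolane-4,4-diyl)dimethanol | CC1(C)OCC(CO)(CO)O1 | intermediate
4 | 2,2-dimethyl-1,3-dioxolane-4,4-dicarbaldehyde | CC1(C)OCC(C=O)(C=O)O1 | intermediate
5 | (E)-3-(trimethylsilyl)prop-2-en-1-ol | C[Si](C)(C)/C=C/CO | starting material
6 | (E)-3-(trimethylsilyl)prop-2-en-1-yl N,N-diisopropylcarbamate | CC(C)N(C(C)C)C(=O)OC/C=C/[Si](C)(C)C | intermediate
7 | [(1S,2E)-1-(N,N-diisopropylcarbamoyloxy)-3-(trimethylsilyl)prop-2-en-1-yl]lithium, formed as its (−)-sparteine complex | [Li][C@H](OC(=O)N(C(C)C)C(C)C)/C=C/[Si](C)(C)C | intermediate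
8 | triisopropoxy[(1R,2E)-1-(N,N-diisopropylcarbamoyloxy)-3-(trimethylsilyl)prop-2-en-1-yl]titanium | CC(C)O[Ti](OC(C)C)(OC(C)C)[C@@H](OC(=O)N(C(C)C)C(C)C)/C=C/[Si](C)(C)C | intermediate
9 | (1Z,3S,4R)-4-[(4R)-4-formyl-2,2-dimethyl-1,3-dioxolan-4-yl]-3-(trimethylsilyl)-4-(triisopropoxytitaniooxy)but-1-en-1-yl N,N-diisopropylcarbamate | O=C[C@]1(OC(C)(C)OC1)[C@@H](O[Ti](OC(C)C)(OC(C)C)OC(C)C)[C@@H]([Si](C)(C)C)/C=C\OC(=O)N(C(C)C)C(C)C | intermediate
10 | (1R,2S,5R,6S)-1-(hydroxymethyl)cyclohex-3-ene-1,2,5,6-tetrol 1,7-O-isopropylidene acetal 5-(N,N-diisopropylcarbamate); free OH at C2 and C6 | CC2(C)OC[C@@]1(O2)[C@@H](O)C=C[C@@H](OC(=O)N(C(C)C)C(C)C)[C@@H]1O | intermediate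
11 | (1S,2S,5R,6S)-2-O-(tert-butyldimethylsilyl)-1,7-O-isopropylidene-1-(hydroxymethyl)cyclohex-3-ene-1,2,5,6-tetrol 5-(N,N-diisopropylcarbamate); free OH at C6 | CC2(C)OC[C@@]1(O2)[C@@H](O[Si](C)(C)C(C)(C)C)C=C[C@@H](OC(=O)N(C(C)C)C(C)C)[C@@H]1O | intermediate
12 | (1S,2S,5R,6S)-2-O-(tert-butyldimethylsilyl)-1,7-O-isopropylidene-1-(hydroxymethyl)cyclohex-3-ene-1,2,5,6-tetrol; free OH at C5 and C6 | CC2(C)OC[C@@]1(O2)[C@@H](O[Si](C)(C)C(C)(C)C)C=C[C@@H](O)[C@@H]1O | intermediate
13 | (1S,2S,5R,6S)-5,6-di-O-benzoyl-2-O-(tert-butyldimethylsilyl)-1,7-O-isopropylidene-1-(hydroxymethyl)cyclohex-3-ene-1,2,5,6-tetrol | CC2(C)OC[C@@]1(O2)[C@@H](O[Si](C)(C)C(C)(C)C)C=C[C@@H](OC(=O)c3ccccc3)[C@@H]1OC(=O)c1ccccc1 | intermediate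
14 | (1R,2S,5R,6S)-1-(hydroxymethyl)cyclohex-3-ene-1,2,5,6-tetrol 5,6-dibenzoate | OC[C@@]1(O)[C@@H](O)C=C[C@@H](OC(=O)c2ccccc2)[C@@H]1OC(=O)c1ccccc1 | intermediate
15 | [(1R,2S,5R,6S)-2-acetoxy-5,6-bis(benzoyloxy)-1-hydroxycyclohex-3-en-1-yl]methyl acetate | CC(=O)OC[C@@]1(O)[C@@H](OC(C)=O)C=C[C@@H](OC(=O)c2ccccc2)[C@@H]1OC(=O)c1ccccc1 | target

Total step count: 10. Longest linear sequence: 9 steps (steps 1–3 and 5–10; step 4 is the one-step side branch).

Steps most likely to fail

**Step 5.** Three things may go wrong.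
- The two formyl groups may be discriminated too weakly, so that C1 forms with the wrong sense relative to C2.
- Peterson elimination or protodesilylation of the β-silyl alkoxide may outrun ring closure.
- Closure may be slow, because the reacting conformer must hold C2 inside against the Z carbamate oxygen (1,3-allylic strain).

The fallback uses known reactions only, sets C1 before any C–C bond is made, forms the two ring bonds in separate steps, and caps O2 before the Lewis acid is added. It sets out from 3 and comes back at 11. Lipase-catalysed mono-acetylation of the prochiral diol 3 with vinyl acetate (the enzyme screened for the S sense, or the diacetate hydrolysed with the complementary enzyme) gives [(4S)-4-(hydroxymethyl)-2,2-dimethyl-1,3-dioxolan-4-yl]methyl acetate F1. Dess–Martin oxidation gives [(4S)-4-formyl-2,2-dimethyl-1,3-dioxolan-4-yl]methyl acetate F2. Homoaldol addition of reagent 8 (made from 6 as in step 5) with aqueous work-up gives (1Z,3S,4R)-4-[(4S)-4-(acetoxymethyl)-2,2-dimethyl-1,3-dioxolan-4-yl]-4-hydroxy-3-(trimethylsilyl)but-1-en-1-yl N,N-diisopropylcarbamate F3. TBSOTf and 2,6-lutidine give its 4-O-tert-butyldimethylsilyl ether F4. K2CO3 in methanol removes the acetate to give (1Z,3S,4R)-4-(tert-butyldimethylsilyloxy)-4-[(4R)-4-(hydroxymethyl)-2,2-dimethyl-1,3-dioxolan-4-yl]-3-(trimethylsilyl)but-1-en-1-yl N,N-diisopropylcarbamate F5. A second Dess–Martin oxidation gives (1Z,3S,4R)-4-(tert-butyldimethylsilyloxy)-4-[(4R)-4-formyl-2,2-dimethyl-1,3-dioxolan-4-yl]-3-(trimethylsilyl)but-1-en-1-yl N,N-diisopropylcarbamate F6. BF3·OEt2 in CH2Cl2 at −78 °C (intramolecular Hosomi–Sakurai reaction) then closes the ring to 11, from which steps 7–10 follow.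

**Step 6.** Silylation may occur at O6 or at both hydroxyls (loss of site selectivity). The fallback replaces steric discrimination by a bridge that only the vicinal trans-diol can accept; it sets out from 10 and comes back at 15. LiAlH4 in refluxing THF gives (1R,2S,5R,6S)-1,7-O-isopropylidene-1-(hydroxymethyl)cyclohex-3-ene-1,2,5,6-tetrol F7. 1,3-Dichloro-1,1,3,3-tetraisopropyldisiloxane and imidazole in DMF should bridge O5 and O6 to give the 5,6-O-(1,1,3,3-tetraisopropyldisiloxane-1,3-diyl) derivative F8. Ac2O, pyridine and DMAP give its 2-acetate F9. HF·pyridine in THF gives (1S,2S,5R,6S)-2-O-acetyl-1,7-O-isopropylidene-1-(hydroxymethyl)cyclohex-3-ene-1,2,5,6-tetrol F10. BzCl, pyridine and DMAP give the 5,6-dibenzoate F11. Aqueous TFA gives (1R,2S,5R,6S)-2-O-acetyl-5,6-di-O-benzoyl-1-(hydroxymethyl)cyclohex-3-ene-1,2,5,6-tetrol F12. AcCl and 2,4,6-collidine in CH2Cl2 at −78 °C acetylate only the primary hydroxyl and give 15.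

**Step 2.** The acetal may form across a 1,3-diol pair (dioxane) or twice (spiro bis-acetal). The fallback sets out from 1 and comes back at 3; regiochemistry is fixed by protecting groups, so only one 1,2-diol is available when the acetal is made. TBSCl and imidazole give 2-methylenepropane-1,3-diyl bis(tert-butyldimethylsilyl) ether F13. OsO4 (cat.) and NMO give 3-(tert-butyldimethylsilyloxy)-2-[(tert-butyldimethylsilyloxy)methyl]propane-1,2-diol F14. 2,2-Dimethoxypropane and pyridinium p-toluenesulfonate give 4,4-bis[(tert-butyldimethylsilyloxy)methyl]-2,2-dimethyl-1,3-dioxolane F15. Bu4NF in THF then gives 3.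

Further compounds
F1 | step 5 | [(4S)-4-(hydroxymethyl)-2,2-dimethyl-1,3-dioxolan-4-yl]methyl acetate | CC1(C)OC[C@@](COC(C)=O)(O1)CO
F2 | step 5 | [(4S)-4-formyl-2,2-dimethyl-1,3-dioxolan-4-yl]methyl acetate | CC1(C)OC[C@@](COC(C)=O)(O1)C=O
F3 | step 5 | (1Z,3S,4R)-4-[(4S)-4-(acetoxymethyl)-2,2-dimethyl-1,3-dioxolan-4-yl]-4-hydroxy-3-(trimethylsilyl)but-1-en-1-yl N,N-diisopropylcarbamate | CC(=O)OC[C@]1(OC(C)(C)OC1)[C@@H](O)[C@@H]([Si](C)(C)C)/C=C\OC(=O)N(C(C)C)C(C)C
F4 | step 5 | (1Z,3S,4R)-4-[(4S)-4-(acetoxymethyl)-2,2-dimethyl-1,3-dioxolan-4-yl]-4-(tert-butyldimethylsilyloxy)-3-(trimethylsilyl)but-1-en-1-yl N,N-diisopropylcarbamate | CC(=O)OC[C@]1(OC(C)(C)OC1)[C@@H](O[Si](C)(C)C(C)(C)C)[C@@H]([Si](C)(C)C)/C=C\OC(=O)N(C(C)C)C(C)C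
F5 | step 5 | (1Z,3S,4R)-4-(tert-butyldimethylsilyloxy)-4-[(4R)-4-(hydroxymethyl)-2,2-dimethyl-1,3-dioxolan-4-yl]-3-(trimethylsilyl)but-1-en-1-yl N,N-diisopropylcarbamate | OC[C@]1(OC(C)(C)OC1)[C@@H](O[Si](C)(C)C(C)(C)C)[C@@H]([Si](C)(C)C)/C=C\OC(=O)N(C(C)C)C(C)C
F6 | step 5 | (1Z,3S,4R)-4-(tert-butyldimethylsilyloxy)-4-[(4R)-4-formyl-2,2-dimethyl-1,3-dioxolan-4-yl]-3-(trimethylsilyl)but-1-en-1-yl N,N-diisopropylcarbamate | O=C[C@]1(OC(C)(C)OC1)[C@@H](O[Si](C)(C)C(C)(C)C)[C@@H]([Si](C)(C)C)/C=C\OC(=O)N(C(C)C)C(C)C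
F7 | step 6 | (1R,2S,5R,6S)-1,7-O-isopropylidene-1-(hydroxymethyl)cyclohex-3-ene-1,2,5,6-tetrol | CC2(C)OC[C@@]1(O2)[C@@H](O)C=C[C@@H](O)[C@@H]1O
F8 | step 6 | (1R,2S,5R,6S)-1,7-O-isopropylidene-5,6-O-(1,1,3,3-tetraisopropyldisiloxane-1,3-diyl)-1-(hydroxymethyl)cyclohex-3-ene-1,2,5,6-tetrol | CC2(C)OC[C@@]1(O2)[C@@H](O)C=C[C@@H](O[Si](C(C)C)(C(C)C)O[Si]3(C(C)C)C(C)C)[C@@H]1O3
F9 | step 6 | (1R,2S,5R,6S)-2-O-acetyl-1,7-O-isopropylidene-5,6-O-(1,1,3,3-tetraisopropyldisiloxane-1,3-diyl)-1-(hydroxymethyl)cyclohex-3-ene-1,2,5,6-tetrol | CC2(C)OC[C@@]1(O2)[C@@H](OC(C)=O)C=C[C@@H](O[Si](C(C)C)(C(C)C)O[Si]3(C(C)C)C(C)C)[C@@H]1O3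
F10 | step 6 | (1S,2S,5R,6S)-2-O-acetyl-1,7-O-isopropylidene-1-(hydroxymethyl)cyclohex-3-ene-1,2,5,6-tetrol | CC2(C)OC[C@@]1(O2)[C@@H](OC(C)=O)C=C[C@@H](O)[C@@H]1O
F11 | step 6 | (1R,2S,5R,6S)-2-O-acetyl-5,6-di-O-benzoyl-1,7-O-isopropylidene-1-(hydroxymethyl)cyclohex-3-ene-1,2,5,6-tetrol | CC2(C)OC[C@@]1(O2)[C@@H](OC(C)=O)C=C[C@@H](OC(=O)c3ccccc3)[C@@H]1OC(=O)c1ccccc1
F12 | step 6 | (1R,2S,5R,6S)-2-O-acetyl-5,6-di-O-benzoyl-1-(hydroxymethyl)cyclohex-3-ene-1,2,5,6-tetrol | OC[C@@]1(O)[C@@H](OC(C)=O)C=C[C@@H](OC(=O)c2ccccc2)[C@@H]1OC(=O)c1ccccc1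
F13 | step 2 | 2-methylenepropane-1,3-diyl bis(tert-butyldimethylsilyl) ether | C=C(CO[Si](C)(C)C(C)(C)C)CO[Si](C)(C)C(C)(C)C
F14 | step 2 | 3-(tert-butyldimethylsilyloxy)-2-[(tert-butyldimethylsilyloxy)methyl]propane-1,2-diol | OCC(O)(CO[Si](C)(C)C(C)(C)C)CO[Si](C)(C)C(C)(C)C
F15 | step 2 | 4,4-bis[(tert-butyldimethylsilyloxy)methyl]-2,2-dimethyl-1,3-dioxolane | CC1(C)OCC(CO[Si](C)(C)C(C)(C)C)(CO[Si](C)(C)C(C)(C)C)O1
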